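**Strategy.** Everything rests on cutting the C1′–C2′ bond of the (E)-3-methylallyl ether that links O7 of the coumarin to the terpenoid. C1′ sits between O7 and C2′ and is at the formaldehyde oxidation level, so it is brought in as the chloromethyl ether of umbelliferone; C2′=C3′(CH3) is the imprint of a syn methyl-metalation of a terminal alkyne. One operation (Zr-catalysed methylalumination, then alkylation of the alkenylalanate) therefore adds the C3′ methyl, fixes the E geometry and joins both halves. The precursor is a C13 terminal alkyne on the 6-oxabicyclo[3.2.1]octane core, made by asymmetric Birch methylation, iodolactonization and radical allylation at C8.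

Key step: step 15

Assumption: in step 2 methyl iodide is taken to enter the chelated potassium amide enolate anti to the CH2OMe arm, which with the (R)-auxiliary gives the (1S) quaternary carbon; if the sense proved opposite, the (S)-auxiliary would be used with no other change.

**Step 1**
Reactants: 1 2-methoxy-5-methylbenzoic acid; 2 (R)-2-(methoxymethyl)pyrrolidine
Product: 4 (2-methoxy-5-methylphenyl)[(2R)-2-(methoxymethyl)pyrrolidin-1-yl]methanone, via acid chloride 3 (not isolated)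
Conditions: (COCl)2, cat. DMF, CH2Cl2, 0 °C to rt; then 2, Et3N, CH2Cl2, 0 °C to rt
Reagents that add atoms: none
Why: Amide formation through the acid chloride (N-acylation) attaches the prolinol-ether auxiliary that directs the Birch alkylation; no stereocentre is formed.

**Step 2**
Reactants: 4 (2-methoxy-5-methylphenyl)[(2R)-2-(methoxymethyl)pyrrolidin-1-yl]methanone
Product: 6 [(1S)-2-methoxy-1,5-dimethylcyclohexa-2,5-dien-1-yl][(2R)-2-(methoxymethyl)pyrrolidin-1-yl]methanone, via potassium amide enolate 5 (not isolated)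
Conditions: K (2.2 equiv), NH3(l)/THF, t-BuOH (1 equiv), −78 °C; then MeI, −78 °C; NH4Cl quench
Reagents that add atoms: methyl iodide, CI
Why: Birch reductive alkylation: reduction with one equivalent of proton source should give the chelated enolate 5 (protonation at C4), and C-methylation on the face anti to the CH2OMe arm should set the quaternary C1 as S.

**Step 3**
Reactants: 6 [(1S)-2-methoxy-1,5-dimethylcyclohexa-2,5-dien-1-yl][(2R)-2-(methoxymethyl)pyrrolidin-1-yl]methanone
Product: 7 (2S)-2-{[(2R)-2-(methoxymethyl)pyrrolidin-1-yl]carbonyl}-2,4-dimethylcyclohex-3-en-1-one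
Conditions: 1 M aq. HCl, MeOH, rt
Reagents that add atoms: water, O
Why: Acid hydrolysis of the enol ether unmasks the ketone, and the trisubstituted alkene cannot move into conjugation because the carbon between it and the ketone is quaternary.

**Step 4**
Reactants: 7 (2S)-2-{[(2R)-2-(methoxymethyl)pyrrolidin-1-yl]carbonyl}-2,4-dimethylcyclohex-3-en-1-one
Product: 8 (1S,5S,8S)-8-iodo-1,5-dimethyl-6-oxabicyclo[3.2.1]octane-2,7-dione
Conditions: I2, THF/H2O (1:1), rt; aq. Na2S2O3/NaHCO3 work-up (auxiliary 2 recovered)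
Reagents that add atoms: iodine, II; water, O
Why: Iodolactonization: the amide oxygen should open the iodonium ion at the tertiary alkene carbon anti to iodine and hydrolysis of the iminium ether releases the auxiliary; the lactone can only bridge cis, which fixes C5 relative to C1 and places iodine on C8 anti to the lactone oxygen.

**Step 5**
Reactants: 8 (1S,5S,8S)-8-iodo-1,5-dimethyl-6-oxabicyclo[3.2.1]octane-2,7-dione
Product: 9 (1S,5S,8R)-1,5-dimethyl-8-(prop-2-en-1-yl)-6-oxabicyclo[3.2.1]octane-2,7-dione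
Conditions: allyltributylstannane (3 equiv), AIBN (cat.), benzene, 80 °C
Reagents that add atoms: allyltributylstannane, C=CC[Sn](CCCC)(CCCC)CCCC
Why: Keck radical allylation: the planar C8 radical should be trapped from the face syn to the flat, hydrogen-free lactone bridge, not from the face shielded by the axial C4–H of the six-membered bridge, so the allyl group ends up syn to the lactone (8R).

**Step 6**
Reactants: 9 (1S,5S,8R)-1,5-dimethyl-8-(prop-2-en-1-yl)-6-oxabicyclo[3.2.1]octane-2,7-dione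
Product: 10 (1S,2R,5S,8R)-2-hydroxy-1,5-dimethyl-8-(prop-2-en-1-yl)-6-oxabicyclo[3.2.1]octan-7-one
Conditions: NaBH4, MeOH/CH2Cl2, −20 to 0 °C
Reagents that add atoms: none
Why: Chemoselective borohydride reduction of the ketone in the presence of the hindered lactone; axial hydride attack anti to the lactone bridge (whose carbonyl on C1 blocks the other face) should give the equatorial 2R alcohol cis to the bridge.

**Step 7**
Reactants: 10 (1S,2R,5S,8R)-2-hydroxy-1,5-dimethyl-8-(prop-2-en-1-yl)-6-oxabicyclo[3.2.1]octan-7-one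
Product: 11 (1S,2R,5S,8R)-2-[(tert-butyldimethylsilyl)oxy]-1,5-dimethyl-8-(prop-2-en-1-yl)-6-oxabicyclo[3.2.1]octan-7-one
Conditions: TBSOTf, 2,6-lutidine, CH2Cl2, 0 °C
Reagents that add atoms: tert-butyldimethylsilyl triflate, CC(C)(C)[Si](C)(C)OS(=O)(=O)C(F)(F)F
Why: Silyl ether protection of the hindered secondary alcohol with the reactive triflate masks the OH against DIBAL-H, the later oxidation and the organoaluminium step.

**Step 8**
Reactants: 11 (1S,2R,5S,8R)-2-[(tert-butyldimethylsilyl)oxy]-1,5-dimethyl-8-(prop-2-en-1-yl)-6-oxabicyclo[3.2.1]octan-7-one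
Product: 12 (1S,2R,5S,8R)-2-[(tert-butyldimethylsilyl)oxy]-1,5-dimethyl-8-(prop-2-en-1-yl)-6-oxabicyclo[3.2.1]octan-7-ol (both C7 epimers)
Conditions: DIBAL-H (1.2 equiv), CH2Cl2, −78 °C; Rochelle salt work-up
Reagents that add atoms: none
Why: Partial reduction of the lactone to the lactol with DIBAL-H at low temperature, where the tetrahedral aluminate should persist until work-up.

**Step 9**
Reactants: 12 (1S,2R,5S,8R)-2-[(tert-butyldimethylsilyl)oxy]-1,5-dimethyl-8-(prop-2-en-1-yl)-6-oxabicyclo[3.2.1]octan-7-ol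
Product: 13 tert-butyl{[(1R,2R,5S,8R)-1,5-dimethyl-8-(prop-2-en-1-yl)-6-oxabicyclo[3.2.1]octan-2-yl]oxy}dimethylsilane
Conditions: Et3SiH (5 equiv), BF3·OEt2 (2 equiv), CH2Cl2, −78 to −30 °C
Reagents that add atoms: none
Why: Ionic hydrogenation of the lactol (oxocarbenium ion at the non-bridgehead C7, hydride from the silane) converts the lactone bridge into the O–CH2 bridge without touching a stereocentre.

**Step 10**
Reactants: 13 tert-butyl{[(1R,2R,5S,8R)-1,5-dimethyl-8-(prop-2-en-1-yl)-6-oxabicyclo[3.2.1]octan-2-yl]oxy}dimethylsilane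
Product: 15 3-[(1R,2R,5S,8R)-2-[(tert-butyldimethylsilyl)oxy]-1,5-dimethyl-6-oxabicyclo[3.2.1]octan-8-yl]propan-1-ol, via B-alkyl-9-BBN 14 (not isolated)
Conditions: 9-BBN, THF, 0 °C to rt; then aq. NaOH, H2O2, 0 °C to rt
Reagents that add atoms: hydrogen peroxide, OO
Why: Anti-Markovnikov hydroboration–oxidation of the terminal alkene gives the primary alcohol.

**Step 11**
Reactants: 15 3-[(1R,2R,5S,8R)-2-[(tert-butyldimethylsilyl)oxy]-1,5-dimethyl-6-oxabicyclo[3.2.1]octan-8-yl]propan-1-ol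
Product: 16 3-[(1R,2R,5S,8R)-2-[(tert-butyldimethylsilyl)oxy]-1,5-dimethyl-6-oxabicyclo[3.2.1]octan-8-yl]propanal
Conditions: Dess–Martin periodinane, NaHCO3, CH2Cl2, rt
Reagents that add atoms: none
Why: Dess–Martin oxidation stops cleanly at the aldehyde under buffered, non-epimerising conditions.

**Step 12**
Reactants: 16 3-[(1R,2R,5S,8R)-2-[(tert-butyldimethylsilyl)oxy]-1,5-dimethyl-6-oxabicyclo[3.2.1]octan-8-yl]propanal
Product: 17 tert-butyl{[(1R,2R,5S,8R)-8-(but-3-yn-1-yl)-1,5-dimethyl-6-oxabicyclo[3.2.1]octan-2-yl]oxy}dimethylsilane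
Conditions: dimethyl (1-diazo-2-oxopropyl)phosphonate, K2CO3, MeOH, 0 °C to rt
Reagents that add atoms: dimethyl (1-diazo-2-oxopropyl)phosphonate, COP(=O)(OC)C(=[N+]=[N-])C(C)=O
Why: Seyferth–Gilbert homologation in the Ohira–Bestmann variant converts the aldehyde into the one-carbon-longer terminal alkyne under mild base.

**Step 13**
Reactants: 18 7-hydroxy-2H-chromen-2-one (umbelliferone)
Product: 19 7-[(methylsulfanyl)methoxy]-2H-chromen-2-one
Conditions: NaH, DMF, 0 °C; chloromethyl methyl sulfide, NaI (cat.), 0 °C to rt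
Reagents that add atoms: chloromethyl methyl sulfide, CSCCl
Why: Williamson O-alkylation of the phenoxide gives the O,S-acetal (MTM ether) that carries the future C1′.

**Step 14**
Reactants: 19 7-[(methylsulfanyl)methoxy]-2H-chromen-2-one
Product: 20 7-(chloromethoxy)-2H-chromen-2-one
Conditions: SO2Cl2 (1.05 equiv), CH2Cl2, 0 °C; volatiles removed, used crude
Reagents that add atoms: sulfuryl chloride, O=S(=O)(Cl)Cl
Why: Chlorinolysis of the O,S-acetal (S-chlorosulfonium ion, loss of MeSCl, chloride capture of the aryloxymethyl cation) gives the α-chloro ether; the sulfide should react far faster than the coumarin C3=C4 bond.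

**Step 15**
Reactants: 17 tert-butyl{[(1R,2R,5S,8R)-8-(but-3-yn-1-yl)-1,5-dimethyl-6-oxabicyclo[3.2.1]octan-2-yl]oxy}dimethylsilane; 20 7-(chloromethoxy)-2H-chromen-2-one
Product: 23 7-{[(2E)-5-[(1R,2R,5S,8R)-2-[(tert-butyldimethylsilyl)oxy]-1,5-dimethyl-6-oxabicyclo[3.2.1]octan-8-yl]-3-methylpent-2-en-1-yl]oxy}-2H-chromen-2-one, via alkenylalane 21 (not isolated), via lithium alanate 22 (not isolated)
Conditions: Me3Al (2.5 equiv), Cp2ZrCl2 (0.25 equiv), CH2Cl2, rt; volatiles and excess Me3Al removed in vacuo; THF, n-BuLi (1.05 equiv), −78 °C; 20 (1.3 equiv) in THF, −78 to −20 °C; cold aq. Rochelle salt quench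
Reagents that add atoms: trimethylaluminium, C[Al](C)C
Why: Zr-catalysed methylalumination adds CH3 and Al syn across the terminal alkyne (methyl to the internal carbon), giving the (E)-2-methylalkenylalane 21; n-BuLi turns it into alanate 22, whose alkenyl group displaces chloride from the α-chloro ether 20 with retention of alkene geometry. The closest known reaction type is Negishi carboalumination followed by C-alkylation of the alkenylalanate with chloromethyl methyl ether or paraformaldehyde to give (E)-3-methylallyl ethers and alcohols. No ring is closed and no stereocentre is formed; the trisubstituted E alkene is fixed by syn carbometalation and stereoretentive substitution at the C–Al bond. The step needs methyl delivery to the internal alkyne carbon (secured by the terminal alkyne and the Zr catalyst), alkenyl rather than methyl or butyl transfer (alkenyl ligands leave mixed alanates preferentially) and attack at the chloromethyl carbon rather than at the coumarin lactone (the α-chloro ether is by far the most electrophilic site at −78 °C, excess Me3Al is removed first and the OH is masked as its TBS ether).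

**Step 16**
Reactants: 23 7-{[(2E)-5-[(1R,2R,5S,8R)-2-[(tert-butyldimethylsilyl)oxy]-1,5-dimethyl-6-oxabicyclo[3.2.1]octan-8-yl]-3-methylpent-2-en-1-yl]oxy}-2H-chromen-2-one
Product: 24 7-{[(2E)-5-[(1R,2R,5S,8R)-2-hydroxy-1,5-dimethyl-6-oxabicyclo[3.2.1]octan-8-yl]-3-methylpent-2-en-1-yl]oxy}-2H-chromen-2-one (target)
Conditions: HF·pyridine, pyridine/THF, 0 °C to rt
Reagents that add atoms: none
Why: Buffered fluoride desilylation frees the secondary alcohol without ionising the allylic aryl ether or opening the coumarin lactone.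

**Compound list**
1 | 2-methoxy-5-methylbenzoic acid | COc1ccc(C)cc1C(=O)O | starting material
2 | (R)-2-(methoxymethyl)pyrrolidine | COC[C@H]1CCCN1 | starting material
3 | 2-methoxy-5-methylbenzoyl chloride | COc1ccc(C)cc1C(Cl)=O | intermediate
4 | (2-methoxy-5-methylphenyl)[(2R)-2-(methoxymethyl)pyrrolidin-1-yl]methanone | COc1ccc(C)cc1C(=O)N1CCC[C@@H]1COC | intermediate
5 | potassium amide enolate of the 1,4-dihydrobenzamide (enolate O syn to the ring OMe) | [K+].[O-]/C(N1CCC[C@@H]1COC)=C1\C(OC)=CCC(C)=C1 | intermediate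
6 | [(1S)-2-methoxy-1,5-dimethylcyclohexa-2,5-dien-1-yl][(2R)-2-(methoxymethyl)pyrrolidin-1-yl]methanone | C[C@]1(C(=O)N2CCC[C@@H]2COC)C=C(C)CC=C1OC | intermediate
7 | (2S)-2-{[(2R)-2-(methoxymethyl)pyrrolidin-1-yl]carbonyl}-2,4-dimethylcyclohex-3-en-1-one | C[C@]1(C(=O)N2CCC[C@@H]2COC)C=C(C)CCC1=O | intermediate
8 | (1S,5S,8S)-8-iodo-1,5-dimethyl-6-oxabicyclo[3.2.1]octane-2,7-dione (iodine anti to the lactone bridge) | I[C@H]1[C@]2(C)C(=O)O[C@@]1(C)CCC2=O | intermediate
9 | (1S,5S,8R)-1,5-dimethyl-8-(prop-2-en-1-yl)-6-oxabicyclo[3.2.1]octane-2,7-dione (allyl syn to the lactone bridge) | C=CC[C@@H]1[C@]2(C)C(=O)O[C@@]1(C)CCC2=O | intermediate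
10 | (1S,2R,5S,8R)-2-hydroxy-1,5-dimethyl-8-(prop-2-en-1-yl)-6-oxabicyclo[3.2.1]octan-7-one | C=CC[C@@H]1[C@]2(C)C(=O)O[C@@]1(C)CC[C@H]2O | intermediate
11 | (1S,2R,5S,8R)-2-[(tert-butyldimethylsilyl)oxy]-1,5-dimethyl-8-(prop-2-en-1-yl)-6-oxabicyclo[3.2.1]octan-7-one | C=CC[C@@H]1[C@]2(C)C(=O)O[C@@]1(C)CC[C@H]2O[Si](C)(C)C(C)(C)C | intermediate
12 | (1S,2R,5S,8R)-2-[(tert-butyldimethylsilyl)oxy]-1,5-dimethyl-8-(prop-2-en-1-yl)-6-oxabicyclo[3.2.1]octan-7-ol, both C7 epimers | C=CC[C@@H]1[C@]2(C)C(O)O[C@@]1(C)CC[C@H]2O[Si](C)(C)C(C)(C)C | intermediate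
13 | tert-butyl{[(1R,2R,5S,8R)-1,5-dimethyl-8-(prop-2-en-1-yl)-6-oxabicyclo[3.2.1]octan-2-yl]oxy}dimethylsilane | C=CC[C@@H]1[C@]2(C)CO[C@@]1(C)CC[C@H]2O[Si](C)(C)C(C)(C)C | intermediate
14 | B-alkyl-9-borabicyclo[3.3.1]nonane adduct of 13 (boron on the terminal carbon) | C3CC4CCCC(C3)B4CCC[C@@H]1[C@]2(C)CO[C@@]1(C)CC[C@H]2O[Si](C)(C)C(C)(C)C | intermediate
15 | 3-[(1R,2R,5S,8R)-2-[(tert-butyldimethylsilyl)oxy]-1,5-dimethyl-6-oxabicyclo[3.2.1]octan-8-yl]propan-1-ol | OCCC[C@@H]1[C@]2(C)CO[C@@]1(C)CC[C@H]2O[Si](C)(C)C(C)(C)C | intermediate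
16 | 3-[(1R,2R,5S,8R)-2-[(tert-butyldimethylsilyl)oxy]-1,5-dimethyl-6-oxabicyclo[3.2.1]octan-8-yl]propanal | O=CCC[C@@H]1[C@]2(C)CO[C@@]1(C)CC[C@H]2O[Si](C)(C)C(C)(C)C | intermediate
17 | tert-butyl{[(1R,2R,5S,8R)-8-(but-3-yn-1-yl)-1,5-dimethyl-6-oxabicyclo[3.2.1]octan-2-yl]oxy}dimethylsilane | C#CCC[C@@H]1[C@]2(C)CO[C@@]1(C)CC[C@H]2O[Si](C)(C)C(C)(C)C | intermediate
18 | 7-hydroxy-2H-chromen-2-one (umbelliferone) | Oc1ccc2ccc(=O)oc2c1 | starting material
19 | 7-[(methylsulfanyl)methoxy]-2H-chromen-2-one | CSCOc1ccc2ccc(=O)oc2c1 | intermediate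
20 | 7-(chloromethoxy)-2H-chromen-2-one | ClCOc1ccc2ccc(=O)oc2c1 | intermediate
21 | (E)-2-methylalkenyl(dimethyl)alane from 17 (CH3 and Al cis) | C/C(=C\[Al](C)C)CC[C@@H]1[C@]2(C)CO[C@@]1(C)CC[C@H]2O[Si](C)(C)C(C)(C)C | intermediate
22 | lithium butyl(dimethyl)[(E)-2-methylalkenyl]alanate from 21 | [Li+].C/C(=C\[Al-](C)(C)CCCC)CC[C@@H]1[C@]2(C)CO[C@@]1(C)CC[C@H]2O[Si](C)(C)C(C)(C)C | intermediate
23 | 7-{[(2E)-5-[(1R,2R,5S,8R)-2-[(tert-butyldimethylsilyl)oxy]-1,5-dimethyl-6-oxabicyclo[3.2.1]octan-8-yl]-3-methylpent-2-en-1-yl]oxy}-2H-chromen-2-one | C/C(=C\COc1ccc2ccc(=O)oc2c1)CC[C@@H]1[C@]2(C)CO[C@@]1(C)CC[C@H]2O[Si](C)(C)C(C)(C)C | intermediate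
24 | 7-{[(2E)-5-[(1R,2R,5S,8R)-2-hydroxy-1,5-dimethyl-6-oxabicyclo[3.2.1]octan-8-yl]-3-methylpent-2-en-1-yl]oxy}-2H-chromen-2-one | C/C(=C\COc1ccc2ccc(=O)oc2c1)CC[C@@H]1[C@]2(C)CO[C@@]1(C)CC[C@H]2O | target

**Totals.** Total step count: 16. Longest linear sequence: 14 steps (steps 1–12, 15 and 16); steps 13 and 14 form the short coumarin branch.

**Steps most likely to fail**

Step 15. The alanate may add to the coumarin lactone or transfer methyl or butyl instead of the alkenyl group, and the chloromethyl ether may decompose before C–C bond formation. The fallback sets out from 17 and forms the same bond by palladium catalysis. Carboalumination of 17 as above followed by iodinolysis (I2, THF, −30 °C) should give the (E)-vinyl iodide tert-butyl{[(1R,2R,5S,8R)-8-[(3E)-4-iodo-3-methylbut-3-en-1-yl]-1,5-dimethyl-6-oxabicyclo[3.2.1]octan-2-yl]oxy}dimethylsilane F1. Umbelliferone 18 is alkylated with (iodomethyl)tributylstannane (K2CO3, DMF) to tributyl{[(2-oxo-2H-chromen-7-yl)oxy]methyl}stannane F2. Stille coupling of F1 with F2 (Pd(PPh3)4, CuI, CsF, DMF, 45 °C), in which the α-oxygenated methylene should transfer in preference to butyl, comes back to the route at 23.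

Step 5. Allyl transfer to the doubly neopentyl C8 radical may be slow, so that reduction of the radical or 1,2-acyloxy migration competes. The fallback sets out from 8 and uses a polarity-matched conjugate radical addition instead. Giese addition to acrolein (Bu3SnH by slow addition, AIBN, excess acrolein, benzene, 80 °C) should give 3-[(1S,5S,8R)-1,5-dimethyl-2,7-dioxo-6-oxabicyclo[3.2.1]octan-8-yl]propanal F3. Ohira–Bestmann homologation of the aldehyde (the hindered α-quaternary ketone should not react) gives (1S,5S,8R)-8-(but-3-yn-1-yl)-1,5-dimethyl-6-oxabicyclo[3.2.1]octane-2,7-dione F4. NaBH4 reduction gives (1S,2R,5S,8R)-8-(but-3-yn-1-yl)-2-hydroxy-1,5-dimethyl-6-oxabicyclo[3.2.1]octan-7-one F5. Silylation with TBSOTf gives (1S,2R,5S,8R)-8-(but-3-yn-1-yl)-2-[(tert-butyldimethylsilyl)oxy]-1,5-dimethyl-6-oxabicyclo[3.2.1]octan-7-one F6. DIBAL-H gives the lactol (1S,2R,5S,8R)-8-(but-3-yn-1-yl)-2-[(tert-butyldimethylsilyl)oxy]-1,5-dimethyl-6-oxabicyclo[3.2.1]octan-7-ol F7, and Et3SiH/BF3·OEt2 reduction of F7 comes back to the route at 17.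

Step 9. Under BF3 the lactol may open to the hydroxy aldehyde, the tertiary C5–O bond may ionise with elimination, or the silyl ether may be lost. The fallback sets out from 11 and closes the ether by C–O bond formation instead of lactol deoxygenation. LiAlH4 (THF, 0 °C) should give the diol (1S,2R,3R,4R)-4-[(tert-butyldimethylsilyl)oxy]-3-(hydroxymethyl)-1,3-dimethyl-2-(prop-2-en-1-yl)cyclohexan-1-ol F8, whose CH2OH and tertiary OH are 1,3-diaxial in the preferred chair. Selective triflation of the primary alcohol (Tf2O, 2,6-lutidine, CH2Cl2, −78 to 0 °C) with in situ 5-exo-tet displacement by the tertiary hydroxyl comes back to the route at 13, with retention at C5.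

**Further compounds**
F1 | step 15 | tert-butyl{[(1R,2R,5S,8R)-8-[(3E)-4-iodo-3-methylbut-3-en-1-yl]-1,5-dimethyl-6-oxabicyclo[3.2.1]octan-2-yl]oxy}dimethylsilane | C/C(=C\I)CC[C@@H]1[C@]2(C)CO[C@@]1(C)CC[C@H]2O[Si](C)(C)C(C)(C)C
F2 | step 15 | tributyl{[(2-oxo-2H-chromen-7-yl)oxy]methyl}stannane | CCCC[Sn](CCCC)(CCCC)COc1ccc2ccc(=O)oc2c1
F3 | step 5 | 3-[(1S,5S,8R)-1,5-dimethyl-2,7-dioxo-6-oxabicyclo[3.2.1]octan-8-yl]propanal | O=CCC[C@@H]1[C@]2(C)C(=O)O[C@@]1(C)CCC2=O
F4 | step 5 | (1S,5S,8R)-8-(but-3-yn-1-yl)-1,5-dimethyl-6-oxabicyclo[3.2.1]octane-2,7-dione | C#CCC[C@@H]1[C@]2(C)C(=O)O[C@@]1(C)CCC2=O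
F5 | step 5 | (1S,2R,5S,8R)-8-(but-3-yn-1-yl)-2-hydroxy-1,5-dimethyl-6-oxabicyclo[3.2.1]octan-7-one | C#CCC[C@@H]1[C@]2(C)C(=O)O[C@@]1(C)CC[C@H]2O
F6 | step 5 | (1S,2R,5S,8R)-8-(but-3-yn-1-yl)-2-[(tert-butyldimethylsilyl)oxy]-1,5-dimethyl-6-oxabicyclo[3.2.1]octan-7-one | C#CCC[C@@H]1[C@]2(C)C(=O)O[C@@]1(C)CC[C@H]2O[Si](C)(C)C(C)(C)C
F7 | step 5 | (1S,2R,5S,8R)-8-(but-3-yn-1-yl)-2-[(tert-butyldimethylsilyl)oxy]-1,5-dimethyl-6-oxabicyclo[3.2.1]octan-7-ol, both C7 epimers | C#CCC[C@@H]1[C@]2(C)C(O)O[C@@]1(C)CC[C@H]2O[Si](C)(C)C(C)(C)C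
F8 | step 9 | (1S,2R,3R,4R)-4-[(tert-butyldimethylsilyl)oxy]-3-(hydroxymethyl)-1,3-dimethyl-2-(prop-2-en-1-yl)cyclohexan-1-ol | C=CC[C@@H]1[C@](C)(CO)[C@H](O[Si](C)(C)C(C)(C)C)CC[C@]1(C)O
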